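**Retrosynthetic overview**
1. Target 25 ⇒ silyl ether 24 ⇒ 5-O-methyl ether 23; the C2–OAr bond of 23 comes from sulfoxide 21 and phenol 22 by addition–elimination.
2. The pyranone ring (ring C, the only ring that is made) is closed from o-hydroxyacetophenone 18 with CS2; the acetyl group is placed on C4a of arene 15 by MOM-directed lithiation.
3. Key disconnection: ring A carries C7–OMe and C8–CH2 (C1″ of the prenyl group) on neighbouring carbons, with the C8a oxygen on the other side of C8. Both bonds are traced to one molecule of 3-methoxy-3-methylbut-1-ene 12 adding across a C7–C8 aryne (oxygen to C7, allyl terminus to C8).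
4. Aryne precursor 10 ⇐ 5-methoxyresorcinol 1 by mono-MOM protection, carbamate-directed C-silylation and base-mediated exchange of carbamate for triflate; 12 ⇐ 2-methylbut-3-en-2-ol 11.
5. Ring order: ring A and the hydroquinone ring are bought; ring C is formed in step 9.

Key step: step 6

Remark on the chemistry: the C–Si bond of the aryne precursor lies between two oxygens and para to a third and is taken to be prone to ipso-protodesilylation. No strongly acidic operation is therefore run between C-silylation and aryne generation, and the oxygen that becomes the triflate is carried as an N-isopropyl carbamate, which directs the lithiation and is removed by base.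

**Route**

Step 1
Reactants: 1 5-methoxyresorcinol; 2 chloromethyl methyl ether
Product: 3 3-methoxy-5-(methoxymethoxy)phenol
Conditions: 2 (1.0 equiv), iPr2NEt, CH2Cl2, 0 °C → rt; chromatography, recovered 1 and bis-ether recycled
Reagents that add atoms: none
Why: Williamson-type O-alkylation of a phenol by the α-chloro ether; the two hydroxyls are equivalent, so one equivalent of 2 should give the mono-ether as main product with no regiochemical question.

Step 2
Reactants: 3 3-methoxy-5-(methoxymethoxy)phenol
Product: 4 3-methoxy-5-(methoxymethoxy)phenyl N-isopropylcarbamate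
Conditions: iPrNCO, Et3N (cat.), CH2Cl2, rt
Reagents that add atoms: isopropyl isocyanate, CC(C)N=C=O
Why: Base-catalysed addition of the phenol to the isocyanate (carbamoylation) should give the N–H carbamate that later serves as directing group and as a base-cleavable mask of the phenol.

Step 3
Reactants: 4 3-methoxy-5-(methoxymethoxy)phenyl N-isopropylcarbamate
Product: 8 5-methoxy-3-(methoxymethoxy)-2-(trimethylsilyl)phenyl N-isopropylcarbamate, via N-silyl carbamate 5 (not isolated), via aryllithium 6 (not isolated), via N-silyl C-silyl carbamate 7 (not isolated)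
Conditions: TBSOTf, TMEDA, Et2O, 0 °C → rt; n-BuLi, TMEDA, −78 °C; TMSCl, −78 °C → rt; aq. NH4Cl work-up
Reagents that add atoms: chlorotrimethylsilane, C[Si](C)(C)Cl; tert-butyldimethylsilyl trifluoromethanesulfonate, CC(C)(C)[Si](C)(C)OS(=O)(=O)C(F)(F)F (its silyl group is carried by 5 to 7 only); n-butyllithium, [Li]CCCC (lithium in 6 only)
Why: Directed ortho-metalation: N-silylation in the flask blocks the carbamate N–H, n-BuLi/TMEDA then removes the ring proton between the carbamate and the MOM ether (the one site flanked by the two strongest directing groups), the aryllithium is C-silylated, and the N–Si bond is hydrolysed on work-up.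

Step 4
Reactants: 8 5-methoxy-3-(methoxymethoxy)-2-(trimethylsilyl)phenyl N-isopropylcarbamate
Product: 10 5-methoxy-3-(methoxymethoxy)-2-(trimethylsilyl)phenyl trifluoromethanesulfonate, via silyl phenol 9 (not isolated)
Conditions: DBU, Et2NH, MeCN, 40 °C; then PhNTf2, rt
Reagents that add atoms: N-phenylbis(trifluoromethanesulfonimide), O=S(=O)(N(c1ccccc1)S(=O)(=O)C(F)(F)F)C(F)(F)F
Why: DBU should trigger E1cB loss of isopropyl isocyanate (trapped by Et2NH as a urea) under basic conditions that spare the aryl–Si bond and the MOM ether, and the released phenoxide is O-sulfonylated by PhNTf2 in the same pot.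

Step 5
Reactants: 11 2-methylbut-3-en-2-ol
Product: 12 3-methoxy-3-methylbut-1-ene
Conditions: KOH (powder), MeI, DMSO, rt; distillation
Reagents that add atoms: iodomethane, CI
Why: Williamson ether synthesis of the tertiary alkoxide with a methyl electrophile that cannot eliminate; the volatile ether is taken off by distillation.

Step 6
Reactants: 10 5-methoxy-3-(methoxymethoxy)-2-(trimethylsilyl)phenyl trifluoromethanesulfonate; 12 3-methoxy-3-methylbut-1-ene
Product: 15 1,5-dimethoxy-3-(methoxymethoxy)-2-(3-methylbut-2-en-1-yl)benzene, via aryne 13 (not isolated), via oxonium zwitterion 14 (not isolated)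
Conditions: CsF (3 equiv), 12 (20 equiv, cosolvent), MeCN, rt → 40 °C, 10 added slowly
Reagents that add atoms: none
Why: Proposed new method: fluoride removes the silyl group of 10 and triflate leaves to give aryne 13, whose triple bond is polarised by the inductively withdrawing OMOM group on the neighbouring carbon (C8a), so the ether oxygen of 12 adds at the remote aryne carbon C7 and the negative charge is placed on C8, as in all additions to 3-alkoxyarynes. In zwitterion 14 the in-plane C8 carbanion, C7, the oxonium oxygen, the quaternary carbon and the vinyl group form a six-atom array, and a charge-accelerated (3,3) shift (in effect an intramolecular SN2′ displacement with the neutral aryl methyl ether as leaving group) forms C8–C1″, breaks O–CMe2 and turns the 1,1-dimethylallyl unit into the prenyl group, leaving the methyl on the C7 oxygen. The closest known reaction types are the aryne aza-Claisen rearrangement of tertiary allylamines, the insertion of arynes into allyl thioethers and the ring-opening capture of arynes by cyclic ethers, which show that such zwitterions rearrange through the aryl anion and that an ether oxygen can add to an aryne; an acyclic allyl ether has not been used in this way. No ring is closed and no stereocentre is formed. The selectivity needed is the site of oxygen attack (C7, not C8), which the C8a OMOM group secures; an ene reaction is not available because the allylic carbon of 12 is quaternary, and the weak nucleophilicity of the hindered ether is answered by using 12 as cosolvent and adding 10 slowly. Ionisation of 14 to an aryl anion and a dimethylallyl cation would be expected to recombine mainly at the unhindered terminus and so lead to the same product.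

Step 7
Reactants: 15 1,5-dimethoxy-3-(methoxymethoxy)-2-(3-methylbut-2-en-1-yl)benzene
Product: 17 1-[4,6-dimethoxy-2-(methoxymethoxy)-3-(3-methylbut-2-en-1-yl)phenyl]ethan-1-one, via aryllithium 16 (not isolated)
Conditions: n-BuLi, THF, −20 → 0 °C; MeC(O)N(OMe)Me, −78 °C → rt; H2O
Reagents that add atoms: N-methoxy-N-methylacetamide, CC(=O)N(C)OC; n-butyllithium, [Li]CCCC (lithium in 16 only)
Why: Directed ortho-metalation followed by Weinreb ketone synthesis: the MOM ether, a stronger director than methoxy, should steer lithiation to the C4a–H between OMOM and OMe and not to the C6–H between two methoxy groups, and the stable tetrahedral adduct of the amide prevents a second addition.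

Step 8
Reactants: 17 1-[4,6-dimethoxy-2-(methoxymethoxy)-3-(3-methylbut-2-en-1-yl)phenyl]ethan-1-one
Product: 18 1-[2-hydroxy-4,6-dimethoxy-3-(3-methylbut-2-en-1-yl)phenyl]ethan-1-one
Conditions: 3 M aq. HCl, MeOH, rt
Reagents that add atoms: none
Why: Acid-catalysed acetal exchange with methanol removes the MOM group under mild conditions, and the released phenol is hydrogen-bonded to the ketone, which lowers its tendency to add to the neighbouring prenyl double bond.

Step 9
Reactants: 18 1-[2-hydroxy-4,6-dimethoxy-3-(3-methylbut-2-en-1-yl)phenyl]ethan-1-one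
Product: 20 5,7-dimethoxy-8-(3-methylbut-2-en-1-yl)-2-(methylsulfanyl)-4H-chromen-4-one, via thione 19 (not isolated)
Conditions: KOtBu, CS2, THF, 0 °C → rt; 1 M HCl; crude 19, MeI, K2CO3, acetone, rt
Reagents that add atoms: carbon disulfide, S=C=S; iodomethane, CI
Why: Claisen-type condensation of the ketone enolate with CS2 gives a β-keto dithioate that cyclises through the only free phenol (C8a–OH) with loss of hydrogen sulfide to thione 19, and S-methylation of its thiolate tautomer fixes the 2-(methylsulfanyl)chromone; ring C can close in one direction only.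

Step 10
Reactants: 20 5,7-dimethoxy-8-(3-methylbut-2-en-1-yl)-2-(methylsulfanyl)-4H-chromen-4-one
Product: 21 5,7-dimethoxy-8-(3-methylbut-2-en-1-yl)-2-(methylsulfinyl)-4H-chromen-4-one (racemic at sulfur)
Conditions: 30% aq. H2O2 (1.2 equiv), (CF3)2CHOH, rt
Reagents that add atoms: hydrogen peroxide, OO
Why: Chemoselective sulfide-to-sulfoxide oxidation by hydrogen peroxide activated through hydrogen bonding in hexafluoroisopropanol, under which isolated alkenes such as the prenyl double bond should not be epoxidised; the sulfur stereocentre is racemic and is lost in the next step.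

Step 11
Reactants: 21 5,7-dimethoxy-8-(3-methylbut-2-en-1-yl)-2-(methylsulfinyl)-4H-chromen-4-one; 22 4-(tert-butyldimethylsilyloxy)phenol
Product: 23 2-[4-(tert-butyldimethylsilyloxy)phenoxy]-5,7-dimethoxy-8-(3-methylbut-2-en-1-yl)-4H-chromen-4-one
Conditions: 22, NaH, THF, 0 °C; then 21, 0 °C → rt
Reagents that add atoms: none
Why: Addition–elimination (vinylogous acyl substitution) at C2: the phenoxide adds to the β-carbon of the chromone enone and methanesulfenate is expelled, the established way from 2-sulfinylchromones to 2-aryloxychromones.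

Step 12
Reactants: 23 2-[4-(tert-butyldimethylsilyloxy)phenoxy]-5,7-dimethoxy-8-(3-methylbut-2-en-1-yl)-4H-chromen-4-one
Product: 24 2-[4-(tert-butyldimethylsilyloxy)phenoxy]-5-hydroxy-7-methoxy-8-(3-methylbut-2-en-1-yl)-4H-chromen-4-one
Conditions: BCl3 (1 M in CH2Cl2), CH2Cl2, −78 → −20 °C; ice-water
Reagents that add atoms: none
Why: Chelation-controlled Lewis-acid ether cleavage: BCl3 binds between the C4 carbonyl and the peri C5 methoxy oxygen and chloride removes that methyl group only, the C7 methyl ether has no neighbouring carbonyl, and the freed C5 hydroxyl is not ortho to the prenyl group, so no chroman can form.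

Step 13
Reactants: 24 2-[4-(tert-butyldimethylsilyloxy)phenoxy]-5-hydroxy-7-methoxy-8-(3-methylbut-2-en-1-yl)-4H-chromen-4-one
Product: 25 7-O-methylepimedonin G, 5-hydroxy-2-(4-hydroxyphenoxy)-7-methoxy-8-(3-methylbut-2-en-1-yl)-4H-chromen-4-one
Conditions: KHF2, MeOH, rt
Reagents that add atoms: none
Why: Fluoride-mediated cleavage of the phenolic silyl ether (Si–F bond formation) under near-neutral conditions, which should leave the 2-aryloxychromone linkage and the prenyl group untouched.

**Compound list**
1 | 5-methoxyresorcinol | COc1cc(O)cc(O)c1 | starting material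
2 | chloromethyl methyl ether | COCCl | starting material
3 | 3-methoxy-5-(methoxymethoxy)phenol | COCOc1cc(O)cc(OC)c1 | intermediate
4 | 3-methoxy-5-(methoxymethoxy)phenyl N-isopropylcarbamate | COCOc1cc(OC)cc(OC(=O)NC(C)C)c1 | intermediate
5 | 3-methoxy-5-(methoxymethoxy)phenyl N-(tert-butyldimethylsilyl)-N-isopropylcarbamate (formed in the flask) | COCOc1cc(OC)cc(OC(=O)N(C(C)C)[Si](C)(C)C(C)(C)C)c1 | intermediate
6 | {2-[N-(tert-butyldimethylsilyl)-N-isopropylcarbamoyloxy]-4-methoxy-6-(methoxymethoxy)phenyl}lithium (formed in the flask) | COCOc1cc(OC)cc(OC(=O)N(C(C)C)[Si](C)(C)C(C)(C)C)c1[Li] | intermediate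
7 | 5-methoxy-3-(methoxymethoxy)-2-(trimethylsilyl)phenyl N-(tert-butyldimethylsilyl)-N-isopropylcarbamate (formed in the flask) | COCOc1cc(OC)cc(OC(=O)N(C(C)C)[Si](C)(C)C(C)(C)C)c1[Si](C)(C)C | intermediate
8 | 5-methoxy-3-(methoxymethoxy)-2-(trimethylsilyl)phenyl N-isopropylcarbamate | COCOc1cc(OC)cc(OC(=O)NC(C)C)c1[Si](C)(C)C | intermediate
9 | 5-methoxy-3-(methoxymethoxy)-2-(trimethylsilyl)phenol (as its DBU salt in the flask) | COCOc1cc(OC)cc(O)c1[Si](C)(C)C | intermediate
10 | 5-methoxy-3-(methoxymethoxy)-2-(trimethylsilyl)phenyl trifluoromethanesulfonate | COc1cc(OCOC)c([Si](C)(C)C)c(OS(=O)(=O)C(F)(F)F)c1 | intermediate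
11 | 2-methylbut-3-en-2-ol | CC(C)(O)C=C | starting material
12 | 3-methoxy-3-methylbut-1-ene | COC(C)(C)C=C | intermediate
13 | 5-methoxy-3-(methoxymethoxy)benzyne, triple bond between the former C–Si and C–OTf carbons (formed in the flask) | COC1=CC#CC(OCOC)=C1 | intermediate
14 | zwitterion: C7 aryl(methyl)(2-methylbut-3-en-2-yl)oxonium with C8 aryl anion (formed in the flask) | COc1cc(OCOC)[c-]c([O+](C)C(C)(C)C=C)c1 | intermediate
15 | 1,5-dimethoxy-3-(methoxymethoxy)-2-(3-methylbut-2-en-1-yl)benzene | COc1cc(OCOC)c(CC=C(C)C)c(OC)c1 | intermediate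
16 | [2,4-dimethoxy-6-(methoxymethoxy)-5-(3-methylbut-2-en-1-yl)phenyl]lithium (formed in the flask) | COc1cc(OC)c(CC=C(C)C)c(OCOC)c1[Li] | intermediate
17 | 1-[4,6-dimethoxy-2-(methoxymethoxy)-3-(3-methylbut-2-en-1-yl)phenyl]ethan-1-one | COc1cc(OC)c(CC=C(C)C)c(OCOC)c1C(C)=O | intermediate
18 | 1-[2-hydroxy-4,6-dimethoxy-3-(3-methylbut-2-en-1-yl)phenyl]ethan-1-one | COc1cc(OC)c(CC=C(C)C)c(O)c1C(C)=O | intermediate
19 | 4-hydroxy-5,7-dimethoxy-8-(3-methylbut-2-en-1-yl)-2H-chromene-2-thione (crude, carried on) | COc1cc(OC)c(CC=C(C)C)c2oc(=S)cc(O)c12 | intermediate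
20 | 5,7-dimethoxy-8-(3-methylbut-2-en-1-yl)-2-(methylsulfanyl)-4H-chromen-4-one | COc1cc(OC)c(CC=C(C)C)c2oc(SC)cc(=O)c12 | intermediate
21 | 5,7-dimethoxy-8-(3-methylbut-2-en-1-yl)-2-(methylsulfinyl)-4H-chromen-4-one (racemic at sulfur) | COc1cc(OC)c(CC=C(C)C)c2oc(S(C)=O)cc(=O)c12 | intermediate
22 | 4-(tert-butyldimethylsilyloxy)phenol | CC(C)(C)[Si](C)(C)Oc1ccc(O)cc1 | starting material
23 | 2-[4-(tert-butyldimethylsilyloxy)phenoxy]-5,7-dimethoxy-8-(3-methylbut-2-en-1-yl)-4H-chromen-4-one | COc1cc(OC)c(CC=C(C)C)c2oc(Oc3ccc(O[Si](C)(C)C(C)(C)C)cc3)cc(=O)c12 | intermediate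
24 | 2-[4-(tert-butyldimethylsilyloxy)phenoxy]-5-hydroxy-7-methoxy-8-(3-methylbut-2-en-1-yl)-4H-chromen-4-one | COc1cc(O)c2c(=O)cc(Oc3ccc(O[Si](C)(C)C(C)(C)C)cc3)oc2c1CC=C(C)C | intermediate
25 | 7-O-methylepimedonin G, 5-hydroxy-2-(4-hydroxyphenoxy)-7-methoxy-8-(3-methylbut-2-en-1-yl)-4H-chromen-4-one | COc1cc(O)c2c(=O)cc(Oc3ccc(O)cc3)oc2c1CC=C(C)C | target

**Totals**
Total step count: 13. Longest linear sequence: 12 steps (1 → 25 through steps 1 to 4 and 6 to 13); step 5 is a one-step side branch.

**Steps most likely to fail**

Step 6 (the new method). The hindered, weakly nucleophilic ether oxygen may be outrun in the capture of aryne 13 by fluoride, by acetonitrile or by a second aryne. Zwitterion 14 may also be protonated before it rearranges and then shed the tertiary allyl group without C–C bond formation, or an ion pair may recombine at the tertiary allyl terminus. The fallback uses known chemistry only; it sets out from phenol 3 and comes back to the route at 15. Phenol 3 would be O-methylated (MeI, K2CO3, acetone) to 1,3-dimethoxy-5-(methoxymethoxy)benzene F1. This would be lithiated ortho to the MOM ether (n-BuLi, THF, 0 °C) to [2,4-dimethoxy-6-(methoxymethoxy)phenyl]lithium F2. Transmetalation with CuBr·SMe2 and alkylation with 1-bromo-3-methylbut-2-ene at its primary carbon would give 15. The C7 methyl ether and the C8 prenyl group are then introduced separately by Williamson etherification, directed ortho-metalation and copper-mediated allylation, and steps 2 to 5 are not needed.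

Step 7. Metalation may occur at the wrong site (the C6–H between the two methoxy groups, or the benzylic and allylic CH2 of the prenyl group), and proton transfer from the amide to the hindered aryllithium may return 15. The fallback sets out from 15 and comes back at 18, so that step 8 is not needed. The MOM ether of 15 would be removed first (aq. HCl, MeOH, rt) to give 3,5-dimethoxy-2-(3-methylbut-2-en-1-yl)phenol F3. Magnesium-mediated ortho-formylation of this phenol (MgCl2, Et3N, paraformaldehyde, MeCN, reflux) can only reach the single free ortho carbon C4a and would give 2-hydroxy-4,6-dimethoxy-3-(3-methylbut-2-en-1-yl)benzaldehyde F4. MeMgBr (excess, THF, 0 °C) would give racemic 2-(1-hydroxyethyl)-3,5-dimethoxy-6-(3-methylbut-2-en-1-yl)phenol F5, and MnO2 (CH2Cl2, rt) would oxidise the benzylic alcohol to ketone 18. C4a is then functionalised under phenoxide control instead of by lithiation.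

Step 12. Lewis-acid cleavage of the C2–OAr ketene-acetal linkage and of the aryl silyl ether may compete with the chelation-controlled loss of the C5 methyl group. The fallback sets out from sulfide 20 and comes back at 24. The C5 methyl ether would be cleaved at the sulfide stage (BCl3, CH2Cl2, −78 → −20 °C), where neither the aryloxy nor the silyl group is present, to give 5-hydroxy-7-methoxy-8-(3-methylbut-2-en-1-yl)-2-(methylsulfanyl)-4H-chromen-4-one F6. Oxidation as in step 10 (H2O2, (CF3)2CHOH, rt) would give racemic 5-hydroxy-7-methoxy-2-(methylsulfinyl)-8-(3-methylbut-2-en-1-yl)-4H-chromen-4-one F7. Displacement with two equivalents of the sodium salt of 22 (THF, rt → 50 °C), one of which is taken up by the chelated C5 hydroxyl, would give 24 directly.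

**Further compounds**
F1 | step 6 | 1,3-dimethoxy-5-(methoxymethoxy)benzene | COCOc1cc(OC)cc(OC)c1
F2 | step 6 | [2,4-dimethoxy-6-(methoxymethoxy)phenyl]lithium | COCOc1cc(OC)cc(OC)c1[Li]
F3 | step 7 | 3,5-dimethoxy-2-(3-methylbut-2-en-1-yl)phenol | COc1cc(O)c(CC=C(C)C)c(OC)c1
F4 | step 7 | 2-hydroxy-4,6-dimethoxy-3-(3-methylbut-2-en-1-yl)benzaldehyde | COc1cc(OC)c(CC=C(C)C)c(O)c1C=O
F5 | step 7 | 2-(1-hydroxyethyl)-3,5-dimethoxy-6-(3-methylbut-2-en-1-yl)phenol (racemic) | COc1cc(OC)c(CC=C(C)C)c(O)c1C(C)O
F6 | step 12 | 5-hydroxy-7-methoxy-8-(3-methylbut-2-en-1-yl)-2-(methylsulfanyl)-4H-chromen-4-one | COc1cc(O)c2c(=O)cc(SC)oc2c1CC=C(C)C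
F7 | step 12 | 5-hydroxy-7-methoxy-2-(methylsulfinyl)-8-(3-methylbut-2-en-1-yl)-4H-chromen-4-one (racemic at sulfur) | COc1cc(O)c2c(=O)cc(S(C)=O)oc2c1CC=C(C)C
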